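**Plan**

- Retrosynthesis: the three methoxymethyl (MOM) ethers come off last. The C3–H bond is traced back to an allyl ester on C3. Ring C is then cut at O1–C8a and C4–C4a, which separates a ring A aryne from a ring B hydroxymethyl malonate.
- Enabling feature: ring C is fused to ring A through the adjacent carbons C8a (bonded to O1) and C4a (bonded to C4), with the C5 oxygen next to C4a. This is the pattern a 3-alkoxyaryne gives when a nucleophile adds at its far carbon and the near carbon is then acylated.
- Further cuts: C6–prenyl and C4a–Si on ring A; C3′–geranyl, C1′–C3 and C3–C2 on ring B.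
- Forward order: rings A and B are bought as phloroglucinol and 4-bromo-2-iodophenol and elaborated separately (steps 1–7 and 8–12). Ring C, the only ring made, closes in step 13, and two steps finish the synthesis.
- Stereochemistry: the single stereocenter C3 (R) comes from ligand-controlled protonation of a palladium enolate in step 14. The E alkene of the geranyl chain is carried in unchanged from geranyl bromide.

Key step: step 13

Assumption: atom labels follow the chroman-4-one skeleton (O1, C2, C3, C4, C4a, C5–C8, C8a; ring B primed), and (S)-t-Bu-PHOX is taken to deliver the proton to the enolate face that gives 3R; if the sense proves opposite, the (R)-ligand is used instead.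

**Route**

Step 1
Reactants: 1 phloroglucinol
Product: 2 3,5-bis(methoxymethoxy)phenol
Conditions: MOMCl (2.0 equiv), K2CO3, acetone, 0 °C → rt; chromatography
Reagents that add atoms: chloromethyl methyl ether, COCCl
Why: Williamson-type O-alkylation of the three equivalent hydroxyls with two equivalents of the chloromethyl ether should give the bis-ether as the main component of a statistical mixture, from which it is separated.

Step 2
Reactants: 2 3,5-bis(methoxymethoxy)phenol
Product: 3 [3,5-bis(methoxymethoxy)phenoxy]tri(propan-2-yl)silane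
Conditions: TIPSCl, imidazole, DMF, rt
Reagents that add atoms: chlorotri(propan-2-yl)silane, CC(C)[Si](Cl)(C(C)C)C(C)C
Why: Standard imidazole-promoted silylation of the remaining phenol installs a bulky, non-coordinating group that keeps the next metalation away from its own ortho carbons.

Step 3
Reactants: 3 [3,5-bis(methoxymethoxy)phenoxy]tri(propan-2-yl)silane; 4 prenyl bromide (1-bromo-3-methylbut-2-ene)
Product: 6 [3,5-bis(methoxymethoxy)-4-(3-methylbut-2-en-1-yl)phenoxy]tri(propan-2-yl)silane, via aryllithium 5 (not isolated)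
Conditions: n-BuLi, THF, 0 °C; CuI (10 mol %), then 4, −78 °C → rt
Reagents that add atoms: none
Why: Directed ortho-metalation places lithium on the carbon flanked by both MOM ethers, and allylic substitution catalysed by monovalent copper at the primary carbon of the bromide (SN2) should give the linear prenyl arene.

Step 4
Reactants: 6 [3,5-bis(methoxymethoxy)-4-(3-methylbut-2-en-1-yl)phenoxy]tri(propan-2-yl)silane
Product: 7 3,5-bis(methoxymethoxy)-4-(3-methylbut-2-en-1-yl)phenol
Conditions: TBAF, THF, 0 °C; aq. NH4Cl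
Reagents that add atoms: none
Why: Fluoride-mediated desilylation of an aryl silyl ether should free the phenol para to the prenyl group and leave the acetals and the alkene untouched.

Step 5
Reactants: 7 3,5-bis(methoxymethoxy)-4-(3-methylbut-2-en-1-yl)phenol
Product: 8 3,5-bis(methoxymethoxy)-4-(3-methylbut-2-en-1-yl)phenyl N-(propan-2-yl)carbamate
Conditions: i-PrNCO, Et3N (cat.), CH2Cl2, rt
Reagents that add atoms: isopropyl isocyanate, CC(C)N=C=O
Why: Amine-catalysed addition of the phenol to the isocyanate (carbamoylation) provides a group that first directs metalation and is later removed under mild base.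

Step 6
Reactants: 8 3,5-bis(methoxymethoxy)-4-(3-methylbut-2-en-1-yl)phenyl N-(propan-2-yl)carbamate
Product: 12 3,5-bis(methoxymethoxy)-4-(3-methylbut-2-en-1-yl)-2-(trimethylsilyl)phenyl N-(propan-2-yl)carbamate, via N-silyl carbamate 9 (not isolated), via aryllithium 10 (not isolated), via bis-silyl carbamate 11 (not isolated)
Conditions: TBSOTf, TMEDA, Et2O, 0 °C → rt; n-BuLi, TMEDA, −78 °C; TMSCl, −78 °C → rt; sat. aq. NH4Cl
Reagents that add atoms: chlorotrimethylsilane, C[Si](C)(C)Cl
Why: Carbamate-directed ortho-metalation with in situ N-silylation (the amine-complexed silyl triflate being too weak a Lewis acid to open the MOM acetals) can lithiate only the two equivalent carbons lying between the carbamate and a MOM ether, so C-silylation is unambiguous and aqueous work-up removes the N-silyl group.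

Step 7
Reactants: 12 3,5-bis(methoxymethoxy)-4-(3-methylbut-2-en-1-yl)-2-(trimethylsilyl)phenyl N-(propan-2-yl)carbamate
Product: 14 3,5-bis(methoxymethoxy)-4-(3-methylbut-2-en-1-yl)-2-(trimethylsilyl)phenyl trifluoromethanesulfonate, via silylphenoxide 13 (not isolated)
Conditions: Et2NH, DBU, MeCN, 40 °C; then PhNTf2, rt
Reagents that add atoms: N-phenylbis(trifluoromethanesulfonimide), O=S(=O)(N(c1ccccc1)S(=O)(=O)C(F)(F)F)C(F)(F)F
Why: Base-induced E1cB fragmentation of the N–H carbamate releases the phenoxide and isopropyl isocyanate (trapped by Et2NH), and O-triflation in the same flask is the established endgame for ortho-silylaryl triflates.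

Step 8
Reactants: 15 4-bromo-2-iodophenol
Product: 16 4-bromo-2-iodo-1-(methoxymethoxy)benzene
Conditions: MOMCl, i-Pr2NEt, CH2Cl2, 0 °C → rt
Reagents that add atoms: chloromethyl methyl ether, COCCl
Why: Williamson-type protection of the phenol as its MOM ether, which also supplies a chelating oxygen for the next step.

Step 9
Reactants: 16 4-bromo-2-iodo-1-(methoxymethoxy)benzene; 17 geranyl bromide ((2E)-1-bromo-3,7-dimethylocta-2,6-diene)
Product: 19 4-bromo-2-[(2E)-3,7-dimethylocta-2,6-dien-1-yl]-1-(methoxymethoxy)benzene, via arylmagnesium chloride 18 (not isolated)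
Conditions: i-PrMgCl·LiCl, THF, −40 °C; CuI (10 mol %), then 17, −40 → 0 °C
Reagents that add atoms: none
Why: Iodine–magnesium exchange is selective for the iodide (faster than bromide and assisted by the ortho MOM oxygen), and allylic substitution catalysed by monovalent copper at the primary carbon of geranyl bromide (SN2) should give the linear chain with the E alkene intact.

Step 10
Reactants: 19 4-bromo-2-[(2E)-3,7-dimethylocta-2,6-dien-1-yl]-1-(methoxymethoxy)benzene
Product: 21 2-[(2E)-3,7-dimethylocta-2,6-dien-1-yl]-4-iodo-1-(methoxymethoxy)benzene, via aryllithium 20 (not isolated)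
Conditions: n-BuLi, THF, −78 °C; I2, −78 °C; aq. Na2S2O3
Reagents that add atoms: iodine, II
Why: Bromine–lithium exchange at −78 °C outpaces any deprotonation, and iodinolysis of the aryllithium supplies the aryl iodide needed for copper catalysis at room temperature.

Step 11
Reactants: 21 2-[(2E)-3,7-dimethylocta-2,6-dien-1-yl]-4-iodo-1-(methoxymethoxy)benzene; 22 diallyl malonate
Product: 23 diallyl 2-{3-[(2E)-3,7-dimethylocta-2,6-dien-1-yl]-4-(methoxymethoxy)phenyl}malonate
Conditions: CuI (5 mol %), 2-picolinic acid (10 mol %), Cs2CO3, 1,4-dioxane, rt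
Reagents that add atoms: none
Why: Ullmann–Hurtley C-arylation of a malonate with an aryl iodide runs at room temperature under copper catalysis and, unlike palladium catalysis, leaves the allyl esters intact.

Step 12
Reactants: 23 diallyl 2-{3-[(2E)-3,7-dimethylocta-2,6-dien-1-yl]-4-(methoxymethoxy)phenyl}malonate
Product: 24 diallyl 2-{3-[(2E)-3,7-dimethylocta-2,6-dien-1-yl]-4-(methoxymethoxy)phenyl}-2-(hydroxymethyl)malonate
Conditions: aq. CH2O (37 %), KHCO3 (cat.), THF, 0 °C → rt; neutral work-up
Reagents that add atoms: formaldehyde, C=O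
Why: Base-catalysed aldol addition (hydroxymethylation) of the acidic aryl malonate C–H to formaldehyde creates the quaternary carbon, and catalytic weak base with neutral work-up keeps the reverse reaction slow.

Step 13
Reactants: 14 3,5-bis(methoxymethoxy)-4-(3-methylbut-2-en-1-yl)-2-(trimethylsilyl)phenyl trifluoromethanesulfonate; 24 diallyl 2-{3-[(2E)-3,7-dimethylocta-2,6-dien-1-yl]-4-(methoxymethoxy)phenyl}-2-(hydroxymethyl)malonate
Product: 27 racemic allyl 3-{3-[(2E)-3,7-dimethylocta-2,6-dien-1-yl]-4-(methoxymethoxy)phenyl}-5,7-bis(methoxymethoxy)-6-(3-methylbut-2-en-1-yl)-4-oxochromane-3-carboxylate, via aryne 25 (not isolated), via aryl anion 26 (not isolated)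
Conditions: CsF (4 equiv), 14 (1.5 equiv, in portions), THF, 65 °C
Reagents that add atoms: none
Why: Proposed new method: fluoride removes the trimethylsilyl group of 14 and triflate departs to give aryne 25 (C4a≡C8a); the primary hydroxyl of 24, activated only by hydrogen bonding to fluoride, adds through oxygen to C8a, and the resulting C4a aryl anion 26 attacks one of the two identical allyl ester carbonyls and expels allyl oxide, so that O1–C8a and C4–C4a form in one operation. The closest known reactions are the aryne annulation of salicylate esters to xanthones (O-arylation followed by acyl substitution by the aryl anion) and the insertion of arynes into O–H bonds of aliphatic alcohols; the new element is the pairing of an aliphatic hydroxyl with a malonate ester as acyl acceptor. Ring C closes by 6-exo-trig addition of the C4a carbanion to the ester carbonyl once the intermolecular C–O bond has formed. C3 becomes a quaternary stereocenter without control and is obtained racemic, which is intended because step 14 removes the ester and sets this center anew. Regiochemistry rests on the C5 methoxymethoxy group, whose inductive effect distorts the aryne so that the nucleophile enters at the remote, unhindered C8a and the charge develops at C4a next to oxygen, and the equivalence of the two esters means either acyl transfer gives 27. Acylation should outrun protonation because the carbonyl is held in a six-membered transition state in THF, which offers no acidic C–H, and retro-aldol loss of formaldehyde is held back because the alcohol stays neutral until it meets the aryne and the quaternary C3 can neither enolise nor eliminate.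

Step 14
Reactants: 27 racemic allyl 3-{3-[(2E)-3,7-dimethylocta-2,6-dien-1-yl]-4-(methoxymethoxy)phenyl}-5,7-bis(methoxymethoxy)-6-(3-methylbut-2-en-1-yl)-4-oxochromane-3-carboxylate
Product: 28 (3R)-3-{3-[(2E)-3,7-dimethylocta-2,6-dien-1-yl]-4-(methoxymethoxy)phenyl}-5,7-bis(methoxymethoxy)-6-(3-methylbut-2-en-1-yl)chroman-4-one
Conditions: Pd2(dba)3 (5 mol %), (S)-t-Bu-PHOX (12.5 mol %), Meldrum's acid (2.5 equiv), 1,4-dioxane, 25 °C
Reagents that add atoms: none
Why: Palladium-catalysed decarboxylative protonation (Tsuji–Trost ionisation of the allyl ester, loss of CO2, then protonation of the PHOX-bound palladium enolate by Meldrum's acid, which also takes up the allyl group) is established for allyl 3-aryl-4-oxochromane-3-carboxylates, and the chiral ligand controls the face of proton delivery that sets C3 as R.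

Step 15
Reactants: 28 (3R)-3-{3-[(2E)-3,7-dimethylocta-2,6-dien-1-yl]-4-(methoxymethoxy)phenyl}-5,7-bis(methoxymethoxy)-6-(3-methylbut-2-en-1-yl)chroman-4-one
Product: 29 (3R)-3-{3-[(2E)-3,7-dimethylocta-2,6-dien-1-yl]-4-hydroxyphenyl}-5,7-dihydroxy-6-(3-methylbut-2-en-1-yl)chroman-4-one
Conditions: HCl (ca. 1 M in MeOH), MeOH/THF, 25 → 40 °C; NaHCO3 quench at full conversion
Reagents that add atoms: none
Why: Acid-catalysed acetal exchange with methanol cleaves the three aryl MOM ethers, and dilute acid near room temperature is chosen so that neither enolisation at C3 nor addition of the free phenols to the prenyl and geranyl alkenes should compete.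

**Compound list**

1 | phloroglucinol | Oc1cc(O)cc(O)c1 | starting material
2 | 3,5-bis(methoxymethoxy)phenol | COCOc1cc(O)cc(OCOC)c1 | intermediate
3 | [3,5-bis(methoxymethoxy)phenoxy]tri(propan-2-yl)silane | COCOc1cc(OCOC)cc(O[Si](C(C)C)(C(C)C)C(C)C)c1 | intermediate
4 | prenyl bromide (1-bromo-3-methylbut-2-ene) | CC(C)=CCBr | starting material
5 | [2,6-bis(methoxymethoxy)-4-(triisopropylsilyloxy)phenyl]lithium | [Li]c1c(OCOC)cc(O[Si](C(C)C)(C(C)C)C(C)C)cc1OCOC | intermediate (not isolated)
6 | [3,5-bis(methoxymethoxy)-4-(3-methylbut-2-en-1-yl)phenoxy]tri(propan-2-yl)silane | COCOc1cc(O[Si](C(C)C)(C(C)C)C(C)C)cc(OCOC)c1CC=C(C)C | intermediate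
7 | 3,5-bis(methoxymethoxy)-4-(3-methylbut-2-en-1-yl)phenol | COCOc1cc(O)cc(OCOC)c1CC=C(C)C | intermediate
8 | 3,5-bis(methoxymethoxy)-4-(3-methylbut-2-en-1-yl)phenyl N-(propan-2-yl)carbamate | COCOc1cc(OC(=O)NC(C)C)cc(OCOC)c1CC=C(C)C | intermediate
9 | N-(tert-butyldimethylsilyl) derivative of 8 | COCOc1cc(OC(=O)N(C(C)C)[Si](C)(C)C(C)(C)C)cc(OCOC)c1CC=C(C)C | intermediate (not isolated)
10 | 2-lithio derivative of 9 (lithium between the carbamate and a MOM ether) | [Li]c1c(OC(=O)N(C(C)C)[Si](C)(C)C(C)(C)C)cc(OCOC)c(CC=C(C)C)c1OCOC | intermediate (not isolated)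
11 | 2-(trimethylsilyl) derivative of 9 | C[Si](C)(C)c1c(OC(=O)N(C(C)C)[Si](C)(C)C(C)(C)C)cc(OCOC)c(CC=C(C)C)c1OCOC | intermediate (not isolated)
12 | 3,5-bis(methoxymethoxy)-4-(3-methylbut-2-en-1-yl)-2-(trimethylsilyl)phenyl N-(propan-2-yl)carbamate | C[Si](C)(C)c1c(OC(=O)NC(C)C)cc(OCOC)c(CC=C(C)C)c1OCOC | intermediate
13 | 3,5-bis(methoxymethoxy)-4-(3-methylbut-2-en-1-yl)-2-(trimethylsilyl)phenolate, DBU-H+ salt | C[Si](C)(C)c1c([O-])cc(OCOC)c(CC=C(C)C)c1OCOC.C1CCC2=[NH+]CCCN2CC1 | intermediate (not isolated)
14 | 3,5-bis(methoxymethoxy)-4-(3-methylbut-2-en-1-yl)-2-(trimethylsilyl)phenyl trifluoromethanesulfonate | COCOc1cc(OS(=O)(=O)C(F)(F)F)c([Si](C)(C)C)c(OCOC)c1CC=C(C)C | intermediate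
15 | 4-bromo-2-iodophenol | Oc1ccc(Br)cc1I | starting material
16 | 4-bromo-2-iodo-1-(methoxymethoxy)benzene | COCOc1ccc(Br)cc1I | intermediate
17 | geranyl bromide ((2E)-1-bromo-3,7-dimethylocta-2,6-diene) | CC(C)=CCC/C(C)=C/CBr | starting material
18 | [5-bromo-2-(methoxymethoxy)phenyl]magnesium chloride | COCOc1ccc(Br)cc1[Mg]Cl | intermediate (not isolated)
19 | 4-bromo-2-[(2E)-3,7-dimethylocta-2,6-dien-1-yl]-1-(methoxymethoxy)benzene | CC(C)=CCC/C(C)=C/Cc1cc(Br)ccc1OCOC | intermediate
20 | {3-[(2E)-3,7-dimethylocta-2,6-dien-1-yl]-4-(methoxymethoxy)phenyl}lithium | CC(C)=CCC/C(C)=C/Cc1cc([Li])ccc1OCOC | intermediate (not isolated)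
21 | 2-[(2E)-3,7-dimethylocta-2,6-dien-1-yl]-4-iodo-1-(methoxymethoxy)benzene | CC(C)=CCC/C(C)=C/Cc1cc(I)ccc1OCOC | intermediate
22 | diallyl malonate | C=CCOC(=O)CC(=O)OCC=C | starting material
23 | diallyl 2-{3-[(2E)-3,7-dimethylocta-2,6-dien-1-yl]-4-(methoxymethoxy)phenyl}malonate | CC(C)=CCC/C(C)=C/Cc1cc(C(C(=O)OCC=C)C(=O)OCC=C)ccc1OCOC | intermediate
24 | diallyl 2-{3-[(2E)-3,7-dimethylocta-2,6-dien-1-yl]-4-(methoxymethoxy)phenyl}-2-(hydroxymethyl)malonate | CC(C)=CCC/C(C)=C/Cc1cc(C(CO)(C(=O)OCC=C)C(=O)OCC=C)ccc1OCOC | intermediate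
25 | 3,5-bis(methoxymethoxy)-4-(3-methylbut-2-en-1-yl)benzyne (triple bond between the former C–Si and C–OTf carbons) | COCOC1=CC#CC(OCOC)=C1CC=C(C)C | intermediate (not isolated)
26 | cesium aryl anion: diallyl 2-{[2-cesio-3,5-bis(methoxymethoxy)-4-(3-methylbut-2-en-1-yl)phenoxy]methyl}-2-{3-[(2E)-3,7-dimethylocta-2,6-dien-1-yl]-4-(methoxymethoxy)phenyl}malonate | CC(C)=CCC/C(C)=C/Cc1cc(C(COc2cc(OCOC)c(CC=C(C)C)c(OCOC)[c-]2)(C(=O)OCC=C)C(=O)OCC=C)ccc1OCOC.[Cs+] | intermediate (not isolated)
27 | racemic allyl 3-{3-[(2E)-3,7-dimethylocta-2,6-dien-1-yl]-4-(methoxymethoxy)phenyl}-5,7-bis(methoxymethoxy)-6-(3-methylbut-2-en-1-yl)-4-oxochromane-3-carboxylate | CC(C)=CCC/C(C)=C/Cc1cc(C2(C(=O)OCC=C)COc3cc(OCOC)c(CC=C(C)C)c(OCOC)c3C2=O)ccc1OCOC | intermediate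
28 | (3R)-3-{3-[(2E)-3,7-dimethylocta-2,6-dien-1-yl]-4-(methoxymethoxy)phenyl}-5,7-bis(methoxymethoxy)-6-(3-methylbut-2-en-1-yl)chroman-4-one | CC(C)=CCC/C(C)=C/Cc1cc([C@@H]2COc3cc(OCOC)c(CC=C(C)C)c(OCOC)c3C2=O)ccc1OCOC | intermediate
29 | (3R)-3-{3-[(2E)-3,7-dimethylocta-2,6-dien-1-yl]-4-hydroxyphenyl}-5,7-dihydroxy-6-(3-methylbut-2-en-1-yl)chroman-4-one | CC(C)=CCC/C(C)=C/Cc1cc([C@@H]2COc3cc(O)c(CC=C(C)C)c(O)c3C2=O)ccc1O | target

**Step count**

Total: 15 steps. Longest linear sequence: 10 steps (steps 1–7, then 13, 14 and 15); the ring B branch is 5 steps (8–12) before the junction.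

**Steps most likely to fail, with fallbacks**

Step 13. Three processes threaten it. The C4a aryl anion may be protonated (by bifluoride or a second molecule of alcohol) before it reaches the ester, leaving an uncyclised aryl ether. Fluoride may promote retro-aldol loss of formaldehyde from the malonate. The released allyl alcohol may consume aryne. The fallback builds ring C by the known addition of arynes into the C–O bond of carboxylic acids and sets out from 14:
- Heating 14 with acrylic acid and CsF in THF at 125 °C (sealed vessel) should give carboxylate O-arylation at C8a, acyl transfer to C4a and oxa-Michael closure, leading to 5,7-bis(methoxymethoxy)-6-(3-methylbut-2-en-1-yl)chroman-4-one F1.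
- Palladium-catalysed ketone α-arylation of F1 with bromide 19 (Pd(OAc)2, P(t-Bu)3·HBF4, NaOt-Bu, toluene, 80 °C) should then give the racemic 3-aryl chroman-4-one tris-MOM ether F2.
- F2 is carried on by the transfer hydrogenation and re-oxidation pair described under step 14, and the sequence returns to the route at 28.

Step 14. Proton delivery to the palladium enolate may show poor facial discrimination, because ring B carries no ortho substituent to differentiate the enolate faces. The fallback sets C3 by dynamic kinetic resolution and sets out from 27: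
- Tsuji decarboxylation–hydrogenolysis (Pd(PPh3)4, HCO2H/Et3N, THF, rt) should give the racemic ketone F2.
- Noyori transfer hydrogenation with RuCl[(R,R)-TsDPEN](p-cymene) and HCO2H/Et3N, under which C3 epimerises faster than the slower enantiomer is reduced, should give (3R,4R)-cis-3-{3-[(2E)-3,7-dimethylocta-2,6-dien-1-yl]-4-(methoxymethoxy)phenyl}-5,7-bis(methoxymethoxy)-6-(3-methylbut-2-en-1-yl)chroman-4-ol F3.
- Dess–Martin oxidation (NaHCO3, CH2Cl2, 0 °C) re-forms the ketone without touching C3 and returns to the route at 28.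

Step 15. The acid needed for the slowest (ring B) acetal may cause enolisation at C3 and so erode the enantiomeric purity; acid may also add the freed phenols across the prenyl and geranyl alkenes. The fallback moves the acid step to a stage where C3 is quaternary and sets out from 27:
- HCl in MeOH should give racemic allyl 3-{3-[(2E)-3,7-dimethylocta-2,6-dien-1-yl]-4-hydroxyphenyl}-5,7-dihydroxy-6-(3-methylbut-2-en-1-yl)-4-oxochromane-3-carboxylate F4; cyclisation still has to be watched here, but no stereocenter is at stake.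
- Silylation (TESOTf, 2,6-lutidine, CH2Cl2, −78 → 0 °C) should give the tris(triethylsilyl) ether F5.
- The conditions of step 14 should then give (3R)-3-{3-[(2E)-3,7-dimethylocta-2,6-dien-1-yl]-4-(triethylsilyloxy)phenyl}-6-(3-methylbut-2-en-1-yl)-5,7-bis(triethylsilyloxy)chroman-4-one F6.
- Buffered fluoride (Et3N·3HF, THF, 0 °C) removes the silyl groups under near-neutral conditions and returns to the route at 29.

**Further compounds**

F1 | step 13 | 5,7-bis(methoxymethoxy)-6-(3-methylbut-2-en-1-yl)chroman-4-one | COCOc1cc2OCCC(=O)c2c(OCOC)c1CC=C(C)C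
F2 | step 13 | racemic 3-{3-[(2E)-3,7-dimethylocta-2,6-dien-1-yl]-4-(methoxymethoxy)phenyl}-5,7-bis(methoxymethoxy)-6-(3-methylbut-2-en-1-yl)chroman-4-one | CC(C)=CCC/C(C)=C/Cc1cc(C2COc3cc(OCOC)c(CC=C(C)C)c(OCOC)c3C2=O)ccc1OCOC
F3 | step 14 | (3R,4R)-cis-3-{3-[(2E)-3,7-dimethylocta-2,6-dien-1-yl]-4-(methoxymethoxy)phenyl}-5,7-bis(methoxymethoxy)-6-(3-methylbut-2-en-1-yl)chroman-4-ol | CC(C)=CCC/C(C)=C/Cc1cc([C@@H]2COc3cc(OCOC)c(CC=C(C)C)c(OCOC)c3[C@@H]2O)ccc1OCOC
F4 | step 15 | racemic allyl 3-{3-[(2E)-3,7-dimethylocta-2,6-dien-1-yl]-4-hydroxyphenyl}-5,7-dihydroxy-6-(3-methylbut-2-en-1-yl)-4-oxochromane-3-carboxylate | CC(C)=CCC/C(C)=C/Cc1cc(C2(C(=O)OCC=C)COc3cc(O)c(CC=C(C)C)c(O)c3C2=O)ccc1O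
F5 | step 15 | racemic allyl 3-{3-[(2E)-3,7-dimethylocta-2,6-dien-1-yl]-4-(triethylsilyloxy)phenyl}-6-(3-methylbut-2-en-1-yl)-4-oxo-5,7-bis(triethylsilyloxy)chromane-3-carboxylate | CC(C)=CCC/C(C)=C/Cc1cc(C2(C(=O)OCC=C)COc3cc(O[Si](CC)(CC)CC)c(CC=C(C)C)c(O[Si](CC)(CC)CC)c3C2=O)ccc1O[Si](CC)(CC)CC
F6 | step 15 | (3R)-3-{3-[(2E)-3,7-dimethylocta-2,6-dien-1-yl]-4-(triethylsilyloxy)phenyl}-6-(3-methylbut-2-en-1-yl)-5,7-bis(triethylsilyloxy)chroman-4-one | CC(C)=CCC/C(C)=C/Cc1cc([C@@H]2COc3cc(O[Si](CC)(CC)CC)c(CC=C(C)C)c(O[Si](CC)(CC)CC)c3C2=O)ccc1O[Si](CC)(CC)CC
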